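We count turnovers. Four flasks are to be judged from three earlier runs.

| flask | substrate | coupling partner | free catalyst | temperature | remark | time |
|---|---|---|---|---|---|---|
| Saturday's | 11 mM | 7.7 mM | 0.55 mM | 10 °C | run made earlier |  |
| Thursday's | 11 mM | 7.7 mM | 0.77 mM | 25 °C | run made earlier |  |
| Friday's | 11 mM | 7.7 mM | 1.2 mM | 10 °C | run made earlier |  |
| delta | 11 mM (fed, over 4.0 h) | 7.70 mM | 0.55 mM | 25 °C | all else is in the flask from the start; the feed brings no volume worth counting | 5.0 h |
| gamma | 11 mM | 7.70 mM (fed, over 4.0 h) | 0.55 mM | 25 °C | all else is in the flask from the start; the feed brings no volume worth counting | 5.0 h |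
| eta | 11 mM | 7.70 mM (fed, over 25 min) | 0.55 mM | 25 °C | all else is in the flask from the start; the feed brings no volume worth counting | 5.0 h |
| beta | 11 mM | 7.70 mM (fed, over 4.0 h) | 0.55 mM |  | the addition at 5 °C, then warmed to 25 °C; the feed brings no volume worth counting | 5.0 h |

| run | time / h | target / % |
|---|---|---|
| Saturday's | 0.833 | 0.5 |
| Saturday's | 2.00 | 1.8 |
| Saturday's | 4.00 | 3.6 |
| Saturday's | 6.00 | 4.6 |
| Thursday's | 0.250 | 0.5 |
| Thursday's | 0.500 | 2.8 |
| Thursday's | 1.33 | 8.6 |
| Thursday's | 3.00 | 19.9 |
| Friday's | 2.00 | 2.8 |
| Friday's | 3.00 | 5.1 |
| Friday's | 5.00 | 8.6 |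
| Friday's | 6.00 | 9.9 |

(standard deviation of a reading: 0.5 percentage points)

- the numbers in the tables scatter with a standard deviation of 0.5 percentage points
- reactions considered so far: coupling partner + free catalyst -> catalyst intermediate A; catalyst intermediate A <-> catalyst intermediate B; substrate + catalyst intermediate B -> catalyst intermediate C; catalyst intermediate C -> released group + catalyst intermediate D; catalyst intermediate D -> free catalyst + target; coupling partner + free catalyst + target -> free catalyst + over-reaction product

* which flask leads in amount of target, in percent of the substrate charged ("all alike" within 1.5 percentage points) (delta / gamma / eta / beta / all alike)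
* how much target is there at the end, in percent of the substrate charged: delta
* how much target is there at the end, in percent of the substrate charged: gamma
* how much target is there at the end, in percent of the substrate charged: eta
* how much target is there at the end, in percent of the substrate charged: beta

The coupling partner is the limiting reagent, charged at 70.0% of the substrate. Each target takes one partner, so Thursday's last reading of 19.9% target had cost 28.4% of the partner's own charge, bound forms and over-reaction not counted. Yet Thursday's later slope is 0.968 of its earlier slope, a reading with a scatter of 0.5 percentage points on each point. Thursday's slowing up to that conversion therefore reads small, and it already sits inside Thursday's mean slope, so we add no separate correction.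

We take that mean slope from 0.500 h to 3.00 h and divide it by Thursday's catalyst share, 7.00% of the substrate charge. This gives the turnover frequency, the target made per charged catalyst per hour at 25 °C: 0.977 h⁻¹.

Eta's catalyst share is 5.00%, so eta should run at a mean 0.0489 h⁻¹ as a fraction of the charge. Thursday's line reaches zero after 0.0906 h, and eta's feed costs a further 0.208 h, its mean delay. Our reckoning for eta is therefore 23.0%.

Delta and gamma have eta's catalyst share, but their feeds run longer than eta's. No earlier run was fed, so we place both below eta without a figure. Beta's addition stands at 5 °C, colder than Saturday's 10 °C, so Saturday's slope over 4.0 h plus one warm hour at eta's rate gives beta an estimate of 7.69%, which we expect to stand high.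

The forecast named eta as leader, with delta 17%, gamma 22%, eta 23% and beta 8%, and said “Eta is essentially a batch run”.

The flasks end with delta 21.4%, gamma 18.2%, eta 23.2% and beta 6.12%, so eta leads.

    coupling partner + free catalyst → catalyst intermediate A (k = 875 M⁻¹ h⁻¹, Ea = 55.0 kJ mol⁻¹)
    catalyst intermediate A ⇌ catalyst intermediate B (K = 44.5, k = 57.1 h⁻¹, Ea = 74.0 kJ mol⁻¹, ΔH = 20.0 kJ mol⁻¹)
    substrate + catalyst intermediate B → catalyst intermediate C (k = 2110 M⁻¹ h⁻¹, Ea = 40.0 kJ mol⁻¹)
    catalyst intermediate C → released group + catalyst intermediate D (k = 1.46 h⁻¹, Ea = 93.0 kJ mol⁻¹)
    catalyst intermediate D → free catalyst + target (k = 344 h⁻¹, Ea = 70.0 kJ mol⁻¹)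
    coupling partner + free catalyst + target → free catalyst + over-reaction product (k = 33900 M⁻² h⁻¹, Ea = 42.0 kJ mol⁻¹)
    (constants at 25 °C)

In eta, catalyst intermediate C holds 67.5% of the catalyst at 5.00 h, and that share times its release constant 1.46 h⁻¹ is 0.986 h⁻¹, beside our turnover frequency of 0.977 h⁻¹. A neighbouring flask is eta with 0.14 mM of free catalyst. The turnover frequency, with the same lag and feed delay, gives it 5.85%, and that neighbouring flask ends at 6.42%.

The data stem from a simulated flask with constants of no real substance, noise included.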